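**Plan**

- Retrosynthesis: the benzofuran is cut at its O1'–C2' bond and at the C2'–C5 bond to the pyran (alkyne annulation on a C5 iodide). The C4 methylene is traced back to a C4 ketone. The resulting 2,3-dihydro-4H-pyran-4-one is cut at C2–C3 and O1–C6.
- Enabling feature: in the dihydropyran ring, O1–C2 is an aldehyde C=O, and C3–C4–C5=C6 is a 1-methoxy-3-silyloxy diene carrying the CH2O arm on its terminus. One [4+2] event therefore gives the ring, the C5=C6 enol ether and both stereocentres.
- Forward order: diene from methyl 3-hydroxypropanoate; pyran ring first; C4 oxygen removed by Luche reduction, Ferrier-type reduction and alkene isomerisation back to the enol ether; C5 iodination.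
- The benzofuran ring is closed last, by Sonogashira coupling and 5-endo cyclisation with an ethynyl hydroquinone ketone; final aryl desilylation.
- Stereochemistry: C2 (R) and C3 (S), trans, are both set by the chiral zirconium binaphtholate in the ring-forming step. No later step breaks a bond at either centre; the C4 carbinol centre of step 8 is transient.

Key step: step 7

Assumption: (R)-3,3'-diiodo-1,1'-bi-2-naphthol is taken as the ligand enantiomer that sends the diene to the Re face of the aldehyde (giving 2R); if a first run shows the opposite sense, the (S)-ligand is used with nothing else changed.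

**Route**

Step 1
Reactants: 1 vanillin
Product: 2 3-methoxy-4-(triisopropylsilyloxy)benzaldehyde
Conditions: TIPSCl, imidazole, DMF, rt
Reagents that add atoms: triisopropylsilyl chloride, CC(C)[Si](Cl)(C(C)C)C(C)C
Why: Standard phenol O-silylation; a bulky aryl silyl ether is chosen because it is inert to the Lewis acid, hydride, acid, ruthenium hydride and palladium steps ahead and falls to buffered fluoride at the end.

Step 2
Reactants: 3 methyl 3-hydroxypropanoate
Product: 4 methyl 3-(tert-butyldimethylsilyloxy)propanoate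
Conditions: TBSCl, imidazole, CH2Cl2, 0 °C to rt
Reagents that add atoms: tert-butyldimethylsilyl chloride, CC(C)(C)[Si](C)(C)Cl
Why: Routine silylation of a primary alcohol, giving an alkyl silyl ether that can later be cleaved by acid in the presence of the aryl silyl ether.

Step 3
Reactants: 4 methyl 3-(tert-butyldimethylsilyloxy)propanoate
Product: 5 3-(tert-butyldimethylsilyloxy)-N-methoxy-N-methylpropanamide
Conditions: MeNH(OMe)·HCl, iPrMgCl, THF, −20 °C
Reagents that add atoms: N,O-dimethylhydroxylamine hydrochloride, CNOC.Cl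
Why: Weinreb amide formation by aminolysis of the ester with the magnesium amide, fast enough at low temperature to avoid β-elimination of the silyloxy group.

Step 4
Reactants: 5 3-(tert-butyldimethylsilyloxy)-N-methoxy-N-methylpropanamide; 6 ethynylmagnesium bromide
Product: 7 5-(tert-butyldimethylsilyloxy)pent-1-yn-3-one
Conditions: THF, 0 °C; inverse quench into cold 1 M HCl
Reagents that add atoms: none
Why: Weinreb ketone synthesis, in which the chelated tetrahedral adduct stops at the ketone stage and the acidic inverse quench keeps the liberated amine from adding to the ynone.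

Step 5
Reactants: 7 5-(tert-butyldimethylsilyloxy)pent-1-yn-3-one
Product: 8 (E)-5-(tert-butyldimethylsilyloxy)-1-methoxypent-1-en-3-one
Conditions: MeOH, DABCO (10 mol%), CH2Cl2, 0 °C to rt
Reagents that add atoms: methanol, CO
Why: Amine-catalysed oxa-Michael addition of methanol to the terminal ynone, which should settle on the more stable E β-methoxy enone.

Step 6
Reactants: 8 (E)-5-(tert-butyldimethylsilyloxy)-1-methoxypent-1-en-3-one
Product: 9 (1E,3Z)-5-(tert-butyldimethylsilyloxy)-1-methoxy-3-(trimethylsilyloxy)penta-1,3-diene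
Conditions: TMSOTf, Et3N, Et2O, −78 to 0 °C; filtered and used without chromatography
Reagents that add atoms: trimethylsilyl trifluoromethanesulfonate, C[Si](C)(C)OS(=O)(=O)C(F)(F)F
Why: Soft enolisation and O-silylation of the ketone CH2 should give mainly the Z silyl enol ether, and because no free enolate is formed the β-silyloxy group is not expelled.

Step 7
Reactants: 2 3-methoxy-4-(triisopropylsilyloxy)benzaldehyde; 9 (1E,3Z)-5-(tert-butyldimethylsilyloxy)-1-methoxy-3-(trimethylsilyloxy)penta-1,3-diene
Product: 11 (2R,3S)-3-[(tert-butyldimethylsilyloxy)methyl]-2-[3-methoxy-4-(triisopropylsilyloxy)phenyl]-2,3-dihydro-4H-pyran-4-one, via silylated anti-aldol adduct 10 (not isolated)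
Conditions: Zr(OtBu)4 (10 mol%), (R)-3,3'-diiodo-1,1'-bi-2-naphthol (12 mol%), n-PrOH, H2O, toluene, −20 °C; then CF3CO2H, CH2Cl2, 0 °C
Reagents that add atoms: none
Why: The binaphtholate complex of tetravalent zirconium activates the aldehyde and the substituted diene terminus adds in a Mukaiyama aldol fashion to form C2–C3 (adduct 10); trifluoroacetic acid then closes O1–C6 by 6-endo-trig conjugate addition of the C2 oxygen to the β-methoxy enone and expels methanol, a formal [4+2]. The closest known reaction type is the zirconium–binaphthol-catalysed, 2,3-trans-selective hetero-Diels–Alder reaction of aldehydes with 1-alkoxy-3-silyloxy dienes bearing an alkyl or alkoxy group at the terminus. C2 (R) is set by catalyst-controlled addition to the Re face of the aldehyde carbonyl. C3 (S) follows from the anti-selective open transition state of the silyl enol ether, which places the aryl and silyloxymethyl groups trans. The step needs enantioselectivity, trans selectivity and survival of the β-silyloxy group: the chiral ligand secures the first, the open transition state together with the thermodynamic preference for the diequatorial trans isomer (C3 is epimerisable α to the ketone) the second, and the short, cold acid treatment the third.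

Step 8
Reactants: 11 (2R,3S)-3-[(tert-butyldimethylsilyloxy)methyl]-2-[3-methoxy-4-(triisopropylsilyloxy)phenyl]-2,3-dihydro-4H-pyran-4-one
Product: 12 (2R,3R,4S)-3-[(tert-butyldimethylsilyloxy)methyl]-2-[3-methoxy-4-(triisopropylsilyloxy)phenyl]-3,4-dihydro-2H-pyran-4-ol
Conditions: NaBH4, CeCl3·7H2O, MeOH, −78 °C; NaHCO3 work-up, used crude
Reagents that add atoms: none
Why: Luche 1,2-reduction of the vinylogous ester carbonyl leaves the enol ether intact; axial hydride delivery should place the C4 hydroxyl trans to the C3 arm, but C4 is erased in step 9, so either epimer serves.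

Step 9
Reactants: 12 (2R,3R,4S)-3-[(tert-butyldimethylsilyloxy)methyl]-2-[3-methoxy-4-(triisopropylsilyloxy)phenyl]-3,4-dihydro-2H-pyran-4-ol
Product: 13 tert-butyl{[(2R,3S)-2-[3-methoxy-4-(triisopropylsilyloxy)phenyl]-3,6-dihydro-2H-pyran-3-yl]methoxy}dimethylsilane
Conditions: Et3SiH, BF3·OEt2, CH2Cl2, −78 °C; Et3N quench
Reagents that add atoms: none
Why: Ferrier-type reductive rearrangement, in which BF3 ionises the allylic hydroxyl to the allyl oxocarbenium ion and the silane delivers hydride to C6, moving the alkene to C4=C5 and removing the C4 oxygen without touching C2 or C3.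

Step 10
Reactants: 13 tert-butyl{[(2R,3S)-2-[3-methoxy-4-(triisopropylsilyloxy)phenyl]-3,6-dihydro-2H-pyran-3-yl]methoxy}dimethylsilane
Product: 14 [(2R,3S)-2-[3-methoxy-4-(triisopropylsilyloxy)phenyl]-3,6-dihydro-2H-pyran-3-yl]methanol
Conditions: CSA (10 mol%), MeOH/CH2Cl2, 0 °C
Reagents that add atoms: none
Why: Acid-catalysed methanolysis cleaves the primary alkyl silyl ether far faster than the aryl silyl ether, and it is placed here because the ring carries no acid-labile enol ether at this stage.

Step 11
Reactants: 14 [(2R,3S)-2-[3-methoxy-4-(triisopropylsilyloxy)phenyl]-3,6-dihydro-2H-pyran-3-yl]methanol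
Product: 15 [(2R,3S)-2-[3-methoxy-4-(triisopropylsilyloxy)phenyl]-3,6-dihydro-2H-pyran-3-yl]methyl acetate
Conditions: Ac2O, pyridine, DMAP (cat.), CH2Cl2, 0 °C to rt
Reagents that add atoms: acetic anhydride, CC(=O)OC(C)=O
Why: Routine acetylation of the only free hydroxyl, which installs the acetate of the target while both phenols are still masked or absent.

Step 12
Reactants: 15 [(2R,3S)-2-[3-methoxy-4-(triisopropylsilyloxy)phenyl]-3,6-dihydro-2H-pyran-3-yl]methyl acetate
Product: 16 [(2R,3S)-2-[3-methoxy-4-(triisopropylsilyloxy)phenyl]-3,4-dihydro-2H-pyran-3-yl]methyl acetate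
Conditions: RuHCl(CO)(PPh3)3 (5 mol%), toluene, 80 °C
Reagents that add atoms: none
Why: Ruthenium hydride-catalysed alkene isomerisation (hydrometalation and β-hydride elimination) of a cyclic allyl ether to the more stable enol ether, known for 3,6-dihydro-2H-pyrans, with the oxygen-conjugated C5=C6 position as the thermodynamic sink.

Step 13
Reactants: 16 [(2R,3S)-2-[3-methoxy-4-(triisopropylsilyloxy)phenyl]-3,4-dihydro-2H-pyran-3-yl]methyl acetate
Product: 17 [(2R,3S)-5-iodo-2-[3-methoxy-4-(triisopropylsilyloxy)phenyl]-3,4-dihydro-2H-pyran-3-yl]methyl acetate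
Conditions: NIS, AgNO3 (20 mol%), MeCN, 60 °C, dark
Reagents that add atoms: N-iodosuccinimide, O=C1CCC(=O)N1I
Why: Electrophilic iodination at the nucleophilic β-carbon C5 of the enol ether followed by loss of the C5 proton, the method used to turn glycals into 2-iodoglycals.

Step 14
Reactants: 18 2-bromo-1,4-dimethoxybenzene
Product: 19 1-(4-bromo-2,5-dimethoxyphenyl)ethanone
Conditions: AcCl, AlCl3, CH2Cl2, 0 °C to rt
Reagents that add atoms: acetyl chloride, CC(Cl)=O
Why: Friedel–Crafts acylation, directed para to bromine and ortho to a methoxy group, which fixes the 1,2,4,5-substitution pattern of the later benzofuran.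

Step 15
Reactants: 19 1-(4-bromo-2,5-dimethoxyphenyl)ethanone
Product: 20 1-(4-bromo-2,5-dihydroxyphenyl)ethanone
Conditions: BBr3, CH2Cl2, −78 °C to rt; H2O
Reagents that add atoms: none
Why: Lewis acid cleavage of both aryl methyl ethers, done before any acid-sensitive group is present.

Step 16
Reactants: 20 1-(4-bromo-2,5-dihydroxyphenyl)ethanone; 21 ethynyltrimethylsilane
Product: 22 1-{2,5-dihydroxy-4-[(trimethylsilyl)ethynyl]phenyl}ethanone
Conditions: PdCl2(PPh3)2 (3 mol%), CuI (5 mol%), Et3N, THF, 50 °C, degassed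
Reagents that add atoms: none
Why: Sonogashira coupling at an aryl bromide activated by the para acetyl group, with the silyl cap slowing premature cyclisation of the ortho hydroxyl onto the alkyne.

Step 17
Reactants: 22 1-{2,5-dihydroxy-4-[(trimethylsilyl)ethynyl]phenyl}ethanone
Product: 23 1-(4-ethynyl-2,5-dihydroxyphenyl)ethanone
Conditions: K2CO3 (0.2 equiv), MeOH, 0 °C, argon
Reagents that add atoms: none
Why: Mild methanolytic C-desilylation of the alkynylsilane, run cold and air-free so that the ethynyl hydroquinone neither cyclises nor oxidises.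

Step 18
Reactants: 17 [(2R,3S)-5-iodo-2-[3-methoxy-4-(triisopropylsilyloxy)phenyl]-3,4-dihydro-2H-pyran-3-yl]methyl acetate; 23 1-(4-ethynyl-2,5-dihydroxyphenyl)ethanone
Product: 25 [(2R,3S)-5-(6-acetyl-5-hydroxy-1-benzofuran-2-yl)-2-[3-methoxy-4-(triisopropylsilyloxy)phenyl]-3,4-dihydro-2H-pyran-3-yl]methyl acetate, via enyne phenol 24 (not isolated)
Conditions: PdCl2(PPh3)2 (5 mol%), CuI (10 mol%), Et3N, DMF, rt then 60 °C, degassed
Reagents that add atoms: none
Why: Sonogashira coupling of the alkenyl iodide gives enyne 24, whose ortho hydroxyl then adds 5-endo-dig to the metal-activated alkyne to close the furan ring, as known for o-ethynylphenols with alkenyl and aryl electrophiles; only one hydroxyl is ortho to the alkyne, so the 6-acetyl-5-hydroxy pattern is fixed.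

Step 19
Reactants: 25 [(2R,3S)-5-(6-acetyl-5-hydroxy-1-benzofuran-2-yl)-2-[3-methoxy-4-(triisopropylsilyloxy)phenyl]-3,4-dihydro-2H-pyran-3-yl]methyl acetate
Product: 26 propolis-benzofuran A
Conditions: TBAF, AcOH, THF, 0 °C
Reagents that add atoms: none
Why: Fluoride cleavage of the aryl silyl ether is very fast, and the acetic acid buffer should keep the primary acetate and the enol ether intact.

**Compound list**

1 | vanillin (4-hydroxy-3-methoxybenzaldehyde) | COc1cc(C=O)ccc1O | starting material
2 | 3-methoxy-4-(triisopropylsilyloxy)benzaldehyde | COc1cc(C=O)ccc1O[Si](C(C)C)(C(C)C)C(C)C | intermediate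
3 | methyl 3-hydroxypropanoate | COC(=O)CCO | starting material
4 | methyl 3-(tert-butyldimethylsilyloxy)propanoate | COC(=O)CCO[Si](C)(C)C(C)(C)C | intermediate
5 | 3-(tert-butyldimethylsilyloxy)-N-methoxy-N-methylpropanamide | CON(C)C(=O)CCO[Si](C)(C)C(C)(C)C | intermediate
6 | ethynylmagnesium bromide | C#C[Mg]Br | starting material
7 | 5-(tert-butyldimethylsilyloxy)pent-1-yn-3-one | C#CC(=O)CCO[Si](C)(C)C(C)(C)C | intermediate
8 | (E)-5-(tert-butyldimethylsilyloxy)-1-methoxypent-1-en-3-one | CO/C=C/C(=O)CCO[Si](C)(C)C(C)(C)C | intermediate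
9 | (1E,3Z)-5-(tert-butyldimethylsilyloxy)-1-methoxy-3-(trimethylsilyloxy)penta-1,3-diene | CO/C=C/C(O[Si](C)(C)C)=C/CO[Si](C)(C)C(C)(C)C | intermediate
10 | (1E,4S,5R)-4-[(tert-butyldimethylsilyloxy)methyl]-1-methoxy-5-[3-methoxy-4-(triisopropylsilyloxy)phenyl]-5-(trimethylsilyloxy)pent-1-en-3-one | COc1cc([C@H](O[Si](C)(C)C)[C@H](CO[Si](C)(C)C(C)(C)C)C(=O)/C=C/OC)ccc1O[Si](C(C)C)(C(C)C)C(C)C | intermediate (not isolated)
11 | (2R,3S)-3-[(tert-butyldimethylsilyloxy)methyl]-2-[3-methoxy-4-(triisopropylsilyloxy)phenyl]-2,3-dihydro-4H-pyran-4-one (trans) | COc1cc([C@@H]2OC=CC(=O)[C@H]2CO[Si](C)(C)C(C)(C)C)ccc1O[Si](C(C)C)(C(C)C)C(C)C | intermediate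
12 | (2R,3R,4S)-3-[(tert-butyldimethylsilyloxy)methyl]-2-[3-methoxy-4-(triisopropylsilyloxy)phenyl]-3,4-dihydro-2H-pyran-4-ol (expected major C4 epimer) | COc1cc([C@@H]2OC=C[C@H](O)[C@H]2CO[Si](C)(C)C(C)(C)C)ccc1O[Si](C(C)C)(C(C)C)C(C)C | intermediate
13 | tert-butyl{[(2R,3S)-2-[3-methoxy-4-(triisopropylsilyloxy)phenyl]-3,6-dihydro-2H-pyran-3-yl]methoxy}dimethylsilane | COc1cc([C@@H]2OCC=C[C@H]2CO[Si](C)(C)C(C)(C)C)ccc1O[Si](C(C)C)(C(C)C)C(C)C | intermediate
14 | [(2R,3S)-2-[3-methoxy-4-(triisopropylsilyloxy)phenyl]-3,6-dihydro-2H-pyran-3-yl]methanol | COc1cc([C@@H]2OCC=C[C@H]2CO)ccc1O[Si](C(C)C)(C(C)C)C(C)C | intermediate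
15 | [(2R,3S)-2-[3-methoxy-4-(triisopropylsilyloxy)phenyl]-3,6-dihydro-2H-pyran-3-yl]methyl acetate | COc1cc([C@@H]2OCC=C[C@H]2COC(C)=O)ccc1O[Si](C(C)C)(C(C)C)C(C)C | intermediate
16 | [(2R,3S)-2-[3-methoxy-4-(triisopropylsilyloxy)phenyl]-3,4-dihydro-2H-pyran-3-yl]methyl acetate | COc1cc([C@@H]2OC=CC[C@H]2COC(C)=O)ccc1O[Si](C(C)C)(C(C)C)C(C)C | intermediate
17 | [(2R,3S)-5-iodo-2-[3-methoxy-4-(triisopropylsilyloxy)phenyl]-3,4-dihydro-2H-pyran-3-yl]methyl acetate | COc1cc([C@@H]2OC=C(I)C[C@H]2COC(C)=O)ccc1O[Si](C(C)C)(C(C)C)C(C)C | intermediate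
18 | 2-bromo-1,4-dimethoxybenzene | COc1ccc(OC)c(Br)c1 | starting material
19 | 1-(4-bromo-2,5-dimethoxyphenyl)ethanone | CC(=O)c1cc(OC)c(Br)cc1OC | intermediate
20 | 1-(4-bromo-2,5-dihydroxyphenyl)ethanone | CC(=O)c1cc(O)c(Br)cc1O | intermediate
21 | ethynyltrimethylsilane | C#C[Si](C)(C)C | starting material
22 | 1-{2,5-dihydroxy-4-[(trimethylsilyl)ethynyl]phenyl}ethanone | CC(=O)c1cc(O)c(C#C[Si](C)(C)C)cc1O | intermediate
23 | 1-(4-ethynyl-2,5-dihydroxyphenyl)ethanone | CC(=O)c1cc(O)c(C#C)cc1O | intermediate
24 | [(2R,3S)-5-[(4-acetyl-2,5-dihydroxyphenyl)ethynyl]-2-[3-methoxy-4-(triisopropylsilyloxy)phenyl]-3,4-dihydro-2H-pyran-3-yl]methyl acetate | COc1cc([C@@H]2OC=C(C#Cc3cc(O)c(C(C)=O)cc3O)C[C@H]2COC(C)=O)ccc1O[Si](C(C)C)(C(C)C)C(C)C | intermediate (not isolated)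
25 | [(2R,3S)-5-(6-acetyl-5-hydroxy-1-benzofuran-2-yl)-2-[3-methoxy-4-(triisopropylsilyloxy)phenyl]-3,4-dihydro-2H-pyran-3-yl]methyl acetate | COc1cc([C@@H]2OC=C(c3cc4cc(O)c(C(C)=O)cc4o3)C[C@H]2COC(C)=O)ccc1O[Si](C(C)C)(C(C)C)C(C)C | intermediate
26 | propolis-benzofuran A, [(2R,3S)-5-(6-acetyl-5-hydroxy-1-benzofuran-2-yl)-2-(4-hydroxy-3-methoxyphenyl)-3,4-dihydro-2H-pyran-3-yl]methyl acetate | COc1cc([C@@H]2OC=C(c3cc4cc(O)c(C(C)=O)cc4o3)C[C@H]2COC(C)=O)ccc1O | target

**Step count and risks**

Total steps: 19. Longest linear sequence: 14 steps (steps 2 to 13, then 18 and 19).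

Steps most likely to fail:

1. Step 7. The electron-rich aldehyde may add slowly, and the allylic silyloxymethyl arm on the diene may erode facial or anti selectivity. The fallback sets out from 2 and 9 and forms the same C2–C3 and O1–C6 bonds by a concerted, endo-selective cycloaddition. The catalyst is the tridentate Schiff-base chromium chloride complex CrCl(L), trivalent chromium, with 4 Å molecular sieves, followed by CF3CO2H. L is the dianion of (1R,2S)-1-{[3-(1-adamantyl)-2-hydroxy-5-methylbenzylidene]amino}indan-2-ol or its enantiomer, whichever gives 2R. This should give the cis isomer (2R,3R)-3-[(tert-butyldimethylsilyloxy)methyl]-2-[3-methoxy-4-(triisopropylsilyloxy)phenyl]-2,3-dihydro-4H-pyran-4-one F1. Because C3 lies α to the ketone, brief treatment with DBU (cat.) in CH2Cl2 at 0 °C should epimerise it to the diequatorial trans isomer, which is 11.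

2. Step 12. The ruthenium hydride may walk the double bond past C4 toward C3, which would scramble the C3 centre or expel the acetate, or the migration may stall. The fallback sets out from 12 and puts the hydride on C4 directly, so no alkene has to migrate. CSA (cat.) in MeOH at 0 °C should effect Ferrier-type allylic transposition with methanol entering at C6, together with loss of the alkyl silyl group. This gives [(2R,3S)-6-methoxy-2-[3-methoxy-4-(triisopropylsilyloxy)phenyl]-3,6-dihydro-2H-pyran-3-yl]methanol F2 as an anomer mixture. LiAlH4 in refluxing THF then displaces the C6 methoxy group in an SN2′ sense with hydride delivery to C4, assisted by the aluminium alkoxide of the C3 arm. This is the known conversion of alkyl 2,3-unsaturated glycosides into 3-deoxyglycals, and it should give [(2R,3S)-2-[3-methoxy-4-(triisopropylsilyloxy)phenyl]-3,4-dihydro-2H-pyran-3-yl]methanol F3. Acetylation (Ac2O, pyridine) comes back to the route at 16.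

3. Step 18. The ethynyl hydroquinone 23 may cyclise on its own or oxidise before it couples, and the enyne may stop short of furan closure. The fallback sets out from 22 and joins a preformed benzofuran to 17 by an sp2–sp2 coupling. TBAF in THF at 60 °C removes the C-silyl group and closes the furan (5-endo-dig) to give 1-(5-hydroxy-1-benzofuran-6-yl)ethanone F4. Iridium-catalysed C–H borylation at the furan C2 position ([Ir(OMe)(cod)]2, 4,4'-di-tert-butyl-2,2'-bipyridine, B2pin2, THF, rt; the transient O-boryl phenol is hydrolysed on work-up) gives 1-[5-hydroxy-2-(4,4,5,5-tetramethyl-1,3,2-dioxaborolan-2-yl)-1-benzofuran-6-yl]ethanone F5. Suzuki–Miyaura coupling of F5 with iodide 17 (Pd(dppf)Cl2, K3PO4, THF/H2O, 40 °C) comes back to the route at 25.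

Further compounds
F1 | step 7 | (2R,3R)-3-[(tert-butyldimethylsilyloxy)methyl]-2-[3-methoxy-4-(triisopropylsilyloxy)phenyl]-2,3-dihydro-4H-pyran-4-one (cis) | COc1cc([C@@H]2OC=CC(=O)[C@@H]2CO[Si](C)(C)C(C)(C)C)ccc1O[Si](C(C)C)(C(C)C)C(C)C
F2 | step 12 | [(2R,3S)-6-methoxy-2-[3-methoxy-4-(triisopropylsilyloxy)phenyl]-3,6-dihydro-2H-pyran-3-yl]methanol (anomer mixture) | COc1cc([C@@H]2OC(OC)C=C[C@H]2CO)ccc1O[Si](C(C)C)(C(C)C)C(C)C
F3 | step 12 | [(2R,3S)-2-[3-methoxy-4-(triisopropylsilyloxy)phenyl]-3,4-dihydro-2H-pyran-3-yl]methanol | COc1cc([C@@H]2OC=CC[C@H]2CO)ccc1O[Si](C(C)C)(C(C)C)C(C)C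
F4 | step 18 | 1-(5-hydroxy-1-benzofuran-6-yl)ethanone | CC(=O)c1cc2occc2cc1O
F5 | step 18 | 1-[5-hydroxy-2-(4,4,5,5-tetramethyl-1,3,2-dioxaborolan-2-yl)-1-benzofuran-6-yl]ethanone | CC(=O)c1cc2oc(B3OC(C)(C)C(C)(C)O3)cc2cc1O
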